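## Retrosynthetic overview

- The target is traced back through debenzylation and desilylation to a cis-3',4'-epoxy-1'-ol. Its C3'–OH and C4'–OMe come from hydroxyl-directed epoxidation and trans-diaxial methanolysis at C4'. The cyclohexene (ring C) comes from ring-closing metathesis of an allyl/but-3-enyl carbinol, made by chelation-controlled allylation of a C1' ketone.
- The strategy rests on C2 of the dihydrobenzofuran. It is one carbon held between the phenol oxygen O1 and the benzylic carbon C3, and it carries C1' at the acyl oxidation level. C2 is therefore the ylide carbon of an acyl sulfonium ylide, and O1–C7a–C3a–C3 is an ortho-quinone methide. A formal [4+1] annulation forms C2–C3 and O1–C2 and closes the dihydrofuran (ring B).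
- The quinone methide is released from a 2-(1-tosylalkyl)phenol made from dihydroconiferyl alcohol and benzyloxyacetaldehyde. The ylide comes from hex-5-en-2-one and dimethyl sulfide and already carries C1', C6', C5' and C4'.
- Ring order: ring A (arene, purchased), ring B (step 7), ring C (step 9).

Key step: step 7

Remark 1: the antipode of the C2-symmetric bis-urea that gives the (2S,3R) series is identified by a test reaction.
Remark 2: in step 11 epoxide methanolysis and silyl ether methanolysis both run to completion under the same acid; the silyl-retaining methoxy diol is taken as the transient, and the order does not change the product.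

## Route

Step 1
Reactants: 1 dihydroconiferyl alcohol
Product: 2 4-[3-(tert-butyldimethylsilyloxy)propyl]-2-methoxyphenol
Conditions: TBSCl (1.05 equiv), imidazole, CH2Cl2, 0 °C
Reagents that add atoms: tert-butyldimethylsilyl chloride, CC(C)(C)[Si](C)(C)Cl
Why: Chemoselective O-silylation, since the unhindered primary alcohol should react faster than the hydrogen-bonded guaiacol hydroxyl with one equivalent of silyl chloride.

Step 2
Reactants: 2 4-[3-(tert-butyldimethylsilyloxy)propyl]-2-methoxyphenol; 3 benzyloxyacetaldehyde
Product: 4 racemic 2-[2-(benzyloxy)-1-hydroxyethyl]-6-methoxy-4-[3-(tert-butyldimethylsilyloxy)propyl]phenol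
Conditions: EtMgBr (1.0 equiv), Et2O, 0 °C; solvent exchange to CH2Cl2; then 3, 0 °C to rt
Reagents that add atoms: none
Why: Casiraghi-type ortho-hydroxyalkylation, in which the bromomagnesium phenoxide binds the aldehyde and delivers it through a six-membered transition state to the only free ortho carbon; the new carbinol centre is racemic and is erased in step 7.

Step 3
Reactants: 4 racemic 2-[2-(benzyloxy)-1-hydroxyethyl]-6-methoxy-4-[3-(tert-butyldimethylsilyloxy)propyl]phenol
Product: 5 racemic 2-[2-(benzyloxy)-1-tosylethyl]-6-methoxy-4-[3-(tert-butyldimethylsilyloxy)propyl]phenol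
Conditions: p-TolSO2H (1.5 equiv), CH2Cl2, 4 Å molecular sieves, rt
Reagents that add atoms: p-toluenesulfinic acid, Cc1ccc(cc1)S(=O)O
Why: Acid-promoted ionisation of the ortho-hydroxybenzylic alcohol and capture of the cation by the sulfinate sulfur should give the benzylic sulfone, the usual preparation of 2-(1-tosylalkyl)phenols, in an aprotic medium that spares the silyl ether.

Step 4
Reactants: 6 hex-5-en-2-one
Product: 8 1-bromohex-5-en-2-one, via silyl enol ether 7 (not isolated)
Conditions: LiN(iPr)2, Me3SiCl (in situ quench), THF, −78 °C; then NBS, THF, −78 to 0 °C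
Reagents that add atoms: N-bromosuccinimide, O=C1CCC(=O)N1Br
Why: Kinetic deprotonation at the methyl group gives the less substituted silyl enol ether, which should be brominated by NBS far faster than the isolated terminal alkene (regioselective alpha-bromination through a silyl enol ether).

Step 5
Reactants: 8 1-bromohex-5-en-2-one; 9 dimethyl sulfide
Product: 10 dimethyl(2-oxohex-5-en-1-yl)sulfonium bromide
Conditions: Me2S (1.5 equiv), acetone, rt
Reagents that add atoms: none
Why: SN2 S-alkylation of dimethyl sulfide by the alpha-bromo ketone should give the sulfonium salt, which precipitates from acetone.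

Step 6
Reactants: 10 dimethyl(2-oxohex-5-en-1-yl)sulfonium bromide
Product: 11 dimethylsulfonium 2-oxohex-5-en-1-ylide
Conditions: NaOH (aq, 1.05 equiv), CHCl3, 0 °C; organic phase dried and used at once
Reagents that add atoms: none
Why: The methylene between sulfonium and carbonyl is acidic, so hydroxide deprotonation gives the carbonyl-stabilised ylide free of bromide, which could otherwise compete for the hydrogen-bond donor in step 7.

Step 7
Reactants: 5 racemic 2-[2-(benzyloxy)-1-tosylethyl]-6-methoxy-4-[3-(tert-butyldimethylsilyloxy)propyl]phenol; 11 dimethylsulfonium 2-oxohex-5-en-1-ylide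
Product: 14 1-[(2S,3R)-3-(benzyloxymethyl)-5-[3-(tert-butyldimethylsilyloxy)propyl]-7-methoxy-2,3-dihydrobenzofuran-2-yl]pent-4-en-1-one, via ortho-quinone methide 12 (not isolated), via phenoxide sulfonium betaine 13 (not isolated)
Conditions: 1,1'-(trans-cyclohexane-1,2-diyl)bis[3-(3,5-bis(trifluoromethyl)phenyl)urea] (10 mol%, antipode chosen to give (2S,3R)-14), Cs2CO3 (1.5 equiv), 11 (1.3 equiv), CH2Cl2, −20 °C
Reagents that add atoms: none
Why: Cs2CO3 deprotonates phenol 5 and 1,4-elimination of p-toluenesulfinate gives quinone methide 12; the ylide carbon of 11 adds to its exocyclic methide carbon (future C3), the ring rearomatises to betaine 13, and the phenoxide displaces dimethyl sulfide at the carbon alpha to the ketone (future C2), so that C2–C3 and O1–C2 form in one flask. The closest known reaction type is the formal [4+1] annulation of ortho-quinone methides generated in situ from 2-(1-tosylalkyl)phenols with carbonyl-stabilised sulfonium ylides, including its variant under chiral hydrogen-bond-donor catalysis. Ring B closes by 5-exo-tet intramolecular SN2 O-alkylation with inversion at C2. C3 is set in the conjugate addition by the bis-urea, which binds the quinone methide carbonyl oxygen through its N–H bonds and shields one face of the methide carbon; C2 follows because the anti betaine closes faster and the C2–H flanked by sulfonium and ketone can equilibrate, so the trans (2S,3R) isomer is expected. The step needs carbon attack at the methide carbon to outrun tautomerisation of 12 to a 2-vinylphenol and needs one enantioface to be preferred; the electron-rich methoxy-substituted ring stabilises 12, slow heterogeneous release of 12 at low temperature into excess ylide keeps its concentration low, and the methoxy group next to the carbonyl oxygen offers the catalyst a second anchoring point.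

Step 8
Reactants: 14 1-[(2S,3R)-3-(benzyloxymethyl)-5-[3-(tert-butyldimethylsilyloxy)propyl]-7-methoxy-2,3-dihydrobenzofuran-2-yl]pent-4-en-1-one
Product: 15 (4S)-4-[(2S,3R)-3-(benzyloxymethyl)-5-[3-(tert-butyldimethylsilyloxy)propyl]-7-methoxy-2,3-dihydrobenzofuran-2-yl]octa-1,7-dien-4-ol
Conditions: TiCl4 (1.1 equiv), CH2Cl2, −78 °C; then allyltrimethylsilane (2 equiv), −78 °C
Reagents that add atoms: allyltrimethylsilane, C=CC[Si](C)(C)C
Why: Chelation-controlled Hosomi–Sakurai allylation, in which TiCl4 bridges the carbonyl oxygen and O1 so that C=O lies syn to C2–O1 and the allylsilane adds anti to C3 on the face of the C2 hydrogen (the Si face), which should give the 1'S carbinol.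

Step 9
Reactants: 15 (4S)-4-[(2S,3R)-3-(benzyloxymethyl)-5-[3-(tert-butyldimethylsilyloxy)propyl]-7-methoxy-2,3-dihydrobenzofuran-2-yl]octa-1,7-dien-4-ol
Product: 16 (1S)-1-[(2S,3R)-3-(benzyloxymethyl)-5-[3-(tert-butyldimethylsilyloxy)propyl]-7-methoxy-2,3-dihydrobenzofuran-2-yl]cyclohex-3-en-1-ol
Conditions: second-generation Grubbs catalyst RuCl2(=CHPh)(H2IMes)(PCy3) (5 mol%), CH2Cl2, 40 °C
Reagents that add atoms: none
Why: Ring-closing metathesis of the allyl and but-3-enyl arms on C1' closes the six-membered ring C with loss of ethylene; the free tertiary hydroxyl is tolerated and no stereocentre is touched.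

Step 10
Reactants: 16 (1S)-1-[(2S,3R)-3-(benzyloxymethyl)-5-[3-(tert-butyldimethylsilyloxy)propyl]-7-methoxy-2,3-dihydrobenzofuran-2-yl]cyclohex-3-en-1-ol
Product: 17 (1S,3S,6R)-3-[(2S,3R)-3-(benzyloxymethyl)-5-[3-(tert-butyldimethylsilyloxy)propyl]-7-methoxy-2,3-dihydrobenzofuran-2-yl]-7-oxabicyclo[4.1.0]heptan-3-ol (epoxide oxygen cis to the C1' hydroxyl)
Conditions: VO(acac)2 (5 mol%), t-BuOOH (1.5 equiv, in decane), CH2Cl2, 0 °C to rt
Reagents that add atoms: tert-butyl hydroperoxide, CC(C)(C)OO
Why: Hydroxyl-directed epoxidation of a homoallylic alcohol, in which the vanadium alkoxide of the pseudoaxial C1' hydroxyl delivers the peroxide oxygen to the same face of the C3'=C4' alkene and so sets C3' and C4' cis to that hydroxyl.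

Step 11
Reactants: 17 (1S,3S,6R)-3-[(2S,3R)-3-(benzyloxymethyl)-5-[3-(tert-butyldimethylsilyloxy)propyl]-7-methoxy-2,3-dihydrobenzofuran-2-yl]-7-oxabicyclo[4.1.0]heptan-3-ol
Product: 19 (1S,3S,4S)-1-[(2S,3R)-3-(benzyloxymethyl)-5-(3-hydroxypropyl)-7-methoxy-2,3-dihydrobenzofuran-2-yl]-4-methoxycyclohexane-1,3-diol, via silyl-retaining methoxy diol 18 (not isolated)
Conditions: camphorsulfonic acid (0.2 equiv), MeOH, 0 °C to rt
Reagents that add atoms: methanol, CO
Why: Acid-catalysed epoxide methanolysis by Fürst–Plattner trans-diaxial opening, where in the half-chair with the large dihydrobenzofuranyl group equatorial and the C1' hydroxyl axial methanol attacks C4' with inversion (the carbon remote from the electron-withdrawing C1' oxygen), the cis epoxy alcohol geometry rules out transannular attack by the C1' hydroxyl, and the same acid removes the primary silyl ether.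

Step 12
Reactants: 19 (1S,3S,4S)-1-[(2S,3R)-3-(benzyloxymethyl)-5-(3-hydroxypropyl)-7-methoxy-2,3-dihydrobenzofuran-2-yl]-4-methoxycyclohexane-1,3-diol
Product: 20 target
Conditions: H2 (1 atm), Pd/C (10 wt% palladium on carbon), EtOAc–MeOH, rt
Reagents that add atoms: none
Why: Hydrogenolysis of the benzyl ether, with nothing else at risk because the ring C2–O1 bond is not benzylic and the benzylic C3 carries only C–C bonds.

## Compound list

1 | dihydroconiferyl alcohol, 4-(3-hydroxypropyl)-2-methoxyphenol | COc1cc(CCCO)ccc1O | starting material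
2 | 4-[3-(tert-butyldimethylsilyloxy)propyl]-2-methoxyphenol | COc1cc(CCCO[Si](C)(C)C(C)(C)C)ccc1O | intermediate
3 | benzyloxyacetaldehyde | O=CCOCc1ccccc1 | starting material
4 | racemic 2-[2-(benzyloxy)-1-hydroxyethyl]-6-methoxy-4-[3-(tert-butyldimethylsilyloxy)propyl]phenol | COc1cc(CCCO[Si](C)(C)C(C)(C)C)cc(C(O)COCc2ccccc2)c1O | intermediate
5 | racemic 2-[2-(benzyloxy)-1-tosylethyl]-6-methoxy-4-[3-(tert-butyldimethylsilyloxy)propyl]phenol | COc1cc(CCCO[Si](C)(C)C(C)(C)C)cc(C(COCc2ccccc2)S(=O)(=O)c2ccc(C)cc2)c1O | intermediate
6 | hex-5-en-2-one | CC(=O)CCC=C | starting material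
7 | 2-(trimethylsilyloxy)hexa-1,5-diene | C=C(O[Si](C)(C)C)CCC=C | intermediate (not isolated)
8 | 1-bromohex-5-en-2-one | BrCC(=O)CCC=C | intermediate
9 | dimethyl sulfide | CSC | starting material
10 | dimethyl(2-oxohex-5-en-1-yl)sulfonium bromide | C[S+](C)CC(=O)CCC=C.[Br-] | intermediate
11 | dimethylsulfonium 2-oxohex-5-en-1-ylide | C[S+](C)[CH-]C(=O)CCC=C | intermediate
12 | (E)-6-[2-(benzyloxy)ethylidene]-2-methoxy-4-[3-(tert-butyldimethylsilyloxy)propyl]cyclohexa-2,4-dien-1-one (ortho-quinone methide) | COC1=CC(CCCO[Si](C)(C)C(C)(C)C)=C/C(=C\COCc2ccccc2)C1=O | intermediate (not isolated)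
13 | anti phenoxide–sulfonium betaine: 2-[3-(benzyloxy)-1-(dimethylsulfonio)-2-oxohept-6-en-... arrangement drawn as the phenoxide bearing CH(CH2OBn)–CH(SMe2+)–C(=O)CH2CH2CH=CH2 at the ortho carbon | COc1cc(CCCO[Si](C)(C)C(C)(C)C)cc([C@H](COCc2ccccc2)[C@@H]([S+](C)C)C(=O)CCC=C)c1[O-] | intermediate (not isolated)
14 | 1-[(2S,3R)-3-(benzyloxymethyl)-5-[3-(tert-butyldimethylsilyloxy)propyl]-7-methoxy-2,3-dihydrobenzofuran-2-yl]pent-4-en-1-one | COc1cc(CCCO[Si](C)(C)C(C)(C)C)cc2c1O[C@H](C(=O)CCC=C)[C@H]2COCc3ccccc3 | intermediate
15 | (4S)-4-[(2S,3R)-3-(benzyloxymethyl)-5-[3-(tert-butyldimethylsilyloxy)propyl]-7-methoxy-2,3-dihydrobenzofuran-2-yl]octa-1,7-dien-4-ol | COc1cc(CCCO[Si](C)(C)C(C)(C)C)cc2c1O[C@H]([C@@](O)(CC=C)CCC=C)[C@H]2COCc3ccccc3 | intermediate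
16 | (1S)-1-[(2S,3R)-3-(benzyloxymethyl)-5-[3-(tert-butyldimethylsilyloxy)propyl]-7-methoxy-2,3-dihydrobenzofuran-2-yl]cyclohex-3-en-1-ol | COc1cc(CCCO[Si](C)(C)C(C)(C)C)cc2c1O[C@H]([C@]3(O)CCC=CC3)[C@H]2COCc4ccccc4 | intermediate
17 | (1S,3S,6R)-3-[(2S,3R)-3-(benzyloxymethyl)-5-[3-(tert-butyldimethylsilyloxy)propyl]-7-methoxy-2,3-dihydrobenzofuran-2-yl]-7-oxabicyclo[4.1.0]heptan-3-ol | COc1cc(CCCO[Si](C)(C)C(C)(C)C)cc2c1O[C@H]([C@]3(O)CC[C@H]4O[C@H]4C3)[C@H]2COCc5ccccc5 | intermediate
18 | (1S,3S,4S)-1-[(2S,3R)-3-(benzyloxymethyl)-5-[3-(tert-butyldimethylsilyloxy)propyl]-7-methoxy-2,3-dihydrobenzofuran-2-yl]-4-methoxycyclohexane-1,3-diol | COc1cc(CCCO[Si](C)(C)C(C)(C)C)cc2c1O[C@H]([C@]3(O)CC[C@H](OC)[C@@H](O)C3)[C@H]2COCc4ccccc4 | intermediate (not isolated)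
19 | (1S,3S,4S)-1-[(2S,3R)-3-(benzyloxymethyl)-5-(3-hydroxypropyl)-7-methoxy-2,3-dihydrobenzofuran-2-yl]-4-methoxycyclohexane-1,3-diol | COc1cc(CCCO)cc2c1O[C@H]([C@]3(O)CC[C@H](OC)[C@@H](O)C3)[C@H]2COCc4ccccc4 | intermediate
20 | (1S,3S,4S)-1-[(2S,3R)-3-(hydroxymethyl)-5-(3-hydroxypropyl)-7-methoxy-2,3-dihydrobenzofuran-2-yl]-4-methoxycyclohexane-1,3-diol | COc1cc(CCCO)cc2c1O[C@H]([C@]1(O)CC[C@H](OC)[C@@H](O)C1)[C@H]2CO | target

## Step count and risks

Total steps: 12. Longest linear sequence: 9 steps (steps 1–3 then 7–12; the ylide branch, steps 4–6 then 7–12, is equally long).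

Steps most likely to fail:

Step 7. The bis-urea may discriminate poorly between the two faces of a quinone methide whose methide carbon carries an alkyl (CH2OBn) group instead of an aryl group. The quinone methide may also tautomerise to a 2-vinylphenol before the ylide adds. The fallback sets out from 5 and 11 and gives up catalyst control: the two are combined with Cs2CO3 alone in CH2Cl2 at room temperature. This catalyst-free annulation should give the racemic trans-ketone F1, whose trans relationship is still fixed by the ring closure. F1 is then resolved by preparative supercritical-fluid chromatography on a polysaccharide chiral stationary phase; the (2S,3R) enantiomer is compound 14, where the route is rejoined.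

Step 8. Chelation may be too weak, because O1 is an aryl ether oxygen of low basicity and the neighbouring methoxy group can compete for the titanium. The facial selectivity at C1' would then erode towards the Felkin–Anh epimer, and the Lewis acid may also cost some silyl ether. The fallback sets out from 14 and replaces substrate control by reagent control: allylboration of the ketone with an enantiopure B-allyl-10-phenyl-9-borabicyclo[3.3.2]decane, using the antipode that adds to the Si face, in Et2O at −78 °C with NaOH/H2O2 work-up. This is a known class of ketone allylboration that needs no chelate, and it returns to the route at 15. It makes no compound outside the list (F0).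

Step 2. The magnesium phenoxide may react sluggishly with the enolisable alpha-alkoxy aldehyde, which can self-condense. The magnesium-bound product may also ionise and be captured by a second phenoxide to give a diarylmethane. The fallback sets out from 2 and builds the same carbinol in two C–C bond formations. Ortho-formylation with MgCl2, Et3N and paraformaldehyde in MeCN at reflux should give 2-hydroxy-3-methoxy-5-[3-(tert-butyldimethylsilyloxy)propyl]benzaldehyde F2. The phenol of F2 is deprotonated with one equivalent of n-BuLi in THF at −78 °C, and (benzyloxymethyl)lithium, generated from tributyl(benzyloxymethyl)stannane and n-BuLi, is added to the aldehyde. This returns to the route at 4.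

## Further compounds

F1 | step 7 | racemic trans-1-[3-(benzyloxymethyl)-5-[3-(tert-butyldimethylsilyloxy)propyl]-7-methoxy-2,3-dihydrobenzofuran-2-yl]pent-4-en-1-one (both enantiomers, written as the pair) | COc1cc(CCCO[Si](C)(C)C(C)(C)C)cc2c1O[C@H](C(=O)CCC=C)[C@H]2COCc3ccccc3.COc1cc(CCCO[Si](C)(C)C(C)(C)C)cc2c1O[C@@H](C(=O)CCC=C)[C@@H]2COCc3ccccc3
F0 | step 8 | none | none
F2 | step 2 | 2-hydroxy-3-methoxy-5-[3-(tert-butyldimethylsilyloxy)propyl]benzaldehyde | COc1cc(CCCO[Si](C)(C)C(C)(C)C)cc(C=O)c1O
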